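**Retrosynthetic overview**
1. The esters are adjusted last. The C8–C9 bond comes from a chelation-controlled Hosomi–Sakurai union of aldehyde 21 (C1–C8) with allylsilane spiroketal 12 (C9–C23); C10 is then set by hydroxyl-directed hydrogenation.
2. 12 comes from the C2-symmetric spiroketal dialdehyde 7 by two successive chelation-controlled organomagnesium additions (C21 arm first, then C11 arm).
3. 7 comes from bis(2-methylpropenyl) spiroketal 6 by ozonolysis. 6 comes from dienyl ketone 4 in one electrochemical, selenium-catalysed double allylic C–H oxygenation/transposition–spiroketalisation that forms the C12–O and C20–O bonds.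
4. 4 comes from two molecules of (S)-citronellic acid (ketene-dimer route). 21 comes from (R)-glyceraldehyde acetonide by crotylboration and a vinylogous Mukaiyama aldol.
5. Ring order: both tetrahydropyran rings of the spiroketal close together in step 2; no other ring is formed.

Assumption: atom labels C1–C23 follow the target chain (C1 = methyl ester carbon, C23 = ketone methyl; the ring oxygens bridge C12/C16 and C16/C20), and commercial (S)-citronellic acid and (R)-glyceraldehyde acetonide are taken as enantiopure.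

Abbreviation used in names from compound 22 onward: Sp = (2S,4S,6S,8S,10S)-8-[(1R)-1-{[tert-butyl(dimethyl)silyl]oxy}-2-oxopropyl]-4,10-dimethyl-1,7-dioxaspiro[5.5]undecan-2-yl.

**Route**

Step 1
Reactants: 1 (S)-citronellic acid (two molecules are joined in this step)
Product: 4 (6S,10S)-2,6,10,14-tetramethylpentadeca-2,13-dien-8-one, via (S)-citronelloyl chloride 2 (not isolated), via alkylketene dimer 3 (not isolated)
Conditions: (COCl)2, cat. DMF, CH2Cl2, 0 °C to rt, evaporate; Et3N, Et2O (1 M), 0 °C to rt, 16 h, filter; 2 M KOH, EtOH/H2O, 80 °C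
Reagents that add atoms: (S)-citronellic acid (second molecule of 1), CC(C)=CCC[C@H](C)CC(=O)O
Why: Dehydrochlorination of 2 gives the aldoketene, two molecules of which combine at high concentration (Sauer ketene dimerisation) faster than the ketene can cyclise onto the remote alkene; alkaline hydrolysis of the β-lactone dimer and decarboxylation of the β-keto acid give the symmetrical C19 ketone, and the β-methyl stereocentres of both molecules of 1 are untouched and become C14 and C18.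

Step 2
Reactants: 4 dienyl ketone
Product: 6 (2S,4S,6S,8S,10S)-4,10-dimethyl-2,8-bis(2-methylprop-1-en-1-yl)-1,7-dioxaspiro[5.5]undecane, via bis(tertiary allylic alcohol) ketone 5 (not isolated)
Conditions: (PhSe)2 (10 mol %), LiClO4 (0.1 M), MeCN/H2O 9:1, graphite anode, Pt cathode, undivided cell, 5 mA cm−2, 4.5 F mol−1, rt; then current off, 2 h
Reagents that add atoms: water, O
Why: Proposed new method: an anodically driven (PhSe)2 cycle is expected to convert each trisubstituted alkene of 4 into the transposed tertiary allylic alcohol 5 (seleniranium formation, Markovnikov capture by water, anodic oxidation to the selenoxide and syn-elimination away from the carbinol), after which the acid generated at the anode ionises these allylic alcohols so that the oxygens of the hydrated C16 ketone close both six-membered rings at the allylic termini C12 and C20, the reversible ionisation funnelling the mixture to the all-equatorial, doubly anomeric spiroketal in which the bought C14 and C18 methyl centres fix C12, C16 and C20; the closest known reactions are the electrochemical oxyselenenylation–deselenenylation of citronellol used for rose oxide and the acid- or Re2O7-mediated allylic transposition–spiroketalisation of keto allylic alcohols, which have not been run as one electrolysis or on a ketone flanked by two prenyl-type alkenes.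

Step 3
Reactants: 6 bis(2-methylpropenyl) spiroketal
Product: 7 (2S,4S,6S,8S,10S)-4,10-dimethyl-1,7-dioxaspiro[5.5]undecane-2,8-dicarbaldehyde
Conditions: O3, CH2Cl2, −78 °C; Me2S, −78 °C to rt
Reagents that add atoms: ozone, [O-][O+]=O
Why: Criegee ozonolysis with reductive work-up cleaves both electron-rich trisubstituted alkenes to α-alkoxy aldehydes while the spiroketal is inert, and C12 and C20 remain in their equatorial (thermodynamic) configuration.

Step 4
Reactants: 7 spiroketal dialdehyde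
Product: 8 (2S,4S,6S,8S,10S)-8-[(1R)-2-ethoxy-1-hydroxyprop-2-en-1-yl]-4,10-dimethyl-1,7-dioxaspiro[5.5]undecane-2-carbaldehyde
Conditions: ethyl vinyl ether, t-BuLi, THF, −78 to 0 °C; MgBr2·OEt2, −78 °C; 7 (2.5 equiv), CH2Cl2, −78 °C; H2O; excess 7 recovered
Reagents that add atoms: ethyl vinyl ether, C=COCC
Why: Cram-chelate addition of the acetyl-anion equivalent (1-ethoxyvinyl)magnesium bromide, with magnesium bridging the formyl and ring oxygens so that attack occurs anti to C19 and gives the C20/C21 threo (21R) alcohol; the two formyl groups of C2-symmetric 7 are homotopic, so mono-addition with 7 in excess gives one compound.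

Step 5
Reactants: 8 hydroxy enol ether aldehyde
Product: 9 (2S,4S,6S,8S,10S)-8-[(1R)-1-{[tert-butyl(dimethyl)silyl]oxy}-2-ethoxyprop-2-en-1-yl]-4,10-dimethyl-1,7-dioxaspiro[5.5]undecane-2-carbaldehyde
Conditions: TBSCl, imidazole, cat. DMAP, DMF, 35 °C
Reagents that add atoms: tert-butyldimethylsilyl chloride, CC(C)(C)[Si](C)(C)Cl
Why: Imidazole-mediated silylation of the only hydroxyl under non-acidic conditions that leave the enol ether and the aldehyde intact; no stereocentre is changed.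

Step 6
Reactants: 9 silyl ether aldehyde
Product: 11 (1R)-1-{[tert-butyl(dimethyl)silyl]oxy}-1-[(2S,4S,6S,8S,10S)-8-{(1S)-1-hydroxy-2-[(trimethylsilyl)methyl]prop-2-en-1-yl}-4,10-dimethyl-1,7-dioxaspiro[5.5]undecan-2-yl]propan-2-one, via enol ether adduct 10 (not isolated)
Conditions: (2-bromoallyl)trimethylsilane, Mg, THF, 50 °C; add to 9, MgBr2·OEt2, CH2Cl2, −78 °C; then 0.1 M HCl, THF, 0 °C, 15 min
Reagents that add atoms: (2-bromoallyl)trimethylsilane, C=C(Br)C[Si](C)(C)C; water, O
Why: Chelation-controlled Grignard addition of the 1-(trimethylsilylmethyl)vinyl conjunctive reagent to the α-alkoxy aldehyde (magnesium bridging formyl and ring oxygens, attack anti to C13) gives the C11/C12 threo (11S) alcohol, and the brief dilute-acid work-up hydrolyses the 1-ethoxyvinyl group to the C22 methyl ketone without protodesilylating the allylsilane.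

Step 7
Reactants: 11 hydroxy allylsilane ketone
Product: 12 C11 triethylsilyl ether of 11 (C9–C23 fragment)
Conditions: TESCl, imidazole, CH2Cl2, 0 °C
Reagents that add atoms: chlorotriethylsilane, CC[Si](Cl)(CC)CC
Why: Silylation of the single free hydroxyl with the more labile triethylsilyl group, chosen so that it can later be removed in the presence of the C21 TBS ether; no stereocentre is affected.

Step 8
Reactants: 13 methyl tiglate
Product: 14 tert-butyl[(1-methoxy-2-methylbuta-1,3-dien-1-yl)oxy]dimethylsilane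
Conditions: LiN(i-Pr)2, THF, −78 °C; TBSCl, DMPU, −78 °C to rt
Reagents that add atoms: tert-butyldimethylsilyl chloride, CC(C)(C)[Si](C)(C)Cl
Why: γ-Deprotonation of the enoate and O-silylation of the dienolate (vinylketene silyl acetal formation) gives the nucleophile for the vinylogous aldol; no stereocentre is formed and the ketene acetal geometry is immaterial.

Step 9
Reactants: 15 (R)-glyceraldehyde acetonide
Product: 16 (1S,2S)-1-[(4R)-2,2-dimethyl-1,3-dioxolan-4-yl]-2-methylbut-3-en-1-ol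
Conditions: (E)-crotylboronic acid pinacol ester, toluene, rt, 48 h; aqueous work-up
Reagents that add atoms: (E)-crotylboronic acid pinacol ester, C/C=C/CB1OC(C)(C)C(C)(C)O1
Why: Crotylboration through a closed Zimmerman–Traxler transition state transfers the E geometry into the C6/C7 anti relationship, and Felkin attack anti to the dioxolane C–O bond of the bought (R)-aldehyde fixes the absolute sense of C6 and C7 (dr about 85:15, minor isomers removed by chromatography).

Step 10
Reactants: 16 homoallylic alcohol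
Product: 17 (4R)-4-{(1S,2S)-1-[(4-methoxybenzyl)oxy]-2-methylbut-3-en-1-yl}-2,2-dimethyl-1,3-dioxolane
Conditions: NaH, PMBCl, cat. Bu4NI, THF/DMF, 0 °C to rt
Reagents that add atoms: 4-methoxybenzyl chloride, COc1ccc(CCl)cc1
Why: Williamson etherification installs at C7 an ether that can chelate SnCl4 in step 15 and be removed oxidatively later; no stereocentre is touched.

Step 11
Reactants: 17 PMB ether
Product: 18 (2R,3S)-3-[(4R)-2,2-dimethyl-1,3-dioxolan-4-yl]-3-[(4-methoxybenzyl)oxy]-2-methylpropanal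
Conditions: OsO4 (2 mol %), NaIO4, 2,6-lutidine, dioxane/H2O, rt
Reagents that add atoms: osmium tetroxide (catalytic oxygen carrier), O=[Os](=O)(=O)=O; sodium periodate, [Na+].[O-]I(=O)(=O)=O
Why: Lemieux–Johnson cleavage (dihydroxylation then periodate scission) of the terminal vinyl group gives the C5 aldehyde, with 2,6-lutidine buffering the mixture so the α-methyl centre C6 is not epimerised (its descriptor changes to R only through priority).

Step 12
Reactants: 18 α-methyl aldehyde; 14 silyl dienolate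
Product: 19 methyl (2E,5R,6S,7S)-7-[(4R)-2,2-dimethyl-1,3-dioxolan-4-yl]-5-hydroxy-7-[(4-methoxybenzyl)oxy]-2,6-dimethylhept-2-enoate
Conditions: BF3·OEt2, CH2Cl2, −78 °C; H2O
Reagents that add atoms: none
Why: Vinylogous Mukaiyama aldol through an open transition state at the γ-carbon of 14, in which Felkin–Anh control by the α-methyl group and 1,3-anti induction by the β-OPMB group reinforce each other in this anti-configured aldehyde to set 5R (5,6-syn, 5,7-anti) and deliver the E-enoate directly.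

Step 13
Reactants: 19 δ-hydroxy enoate
Product: 20 methyl (2E,5R,6S,7S)-7-[(4R)-2,2-dimethyl-1,3-dioxolan-4-yl]-7-[(4-methoxybenzyl)oxy]-2,6-dimethyl-5-(propanoyloxy)hept-2-enoate
Conditions: (EtCO)2O, Et3N, cat. DMAP, CH2Cl2, rt
Reagents that add atoms: propanoic anhydride, CCC(=O)OC(=O)CC
Why: DMAP-catalysed acylation of the only free hydroxyl installs the final C5 propanoate with retention.

Step 14
Reactants: 20 acetonide ester
Product: 21 methyl (2E,5R,6S,7S)-7-[(4-methoxybenzyl)oxy]-2,6-dimethyl-8-oxo-5-(propanoyloxy)oct-2-enoate (C1–C8 fragment)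
Conditions: H5IO6, EtOAc, rt
Reagents that add atoms: none
Why: Periodic acid hydrolyses the terminal acetonide and cleaves the resulting 1,2-diol in one flask (glycol cleavage), unveiling the C8 aldehyde and discarding the glyceraldehyde-derived centre after it has controlled C6 and C7.

Step 15
Reactants: 21 C1–C8 aldehyde; 12 C9–C23 allylsilane
Product: 22 methyl (2E,5R,6S,7S,8S,11S)-8-hydroxy-7-[(4-methoxybenzyl)oxy]-2,6-dimethyl-10-methylidene-5-(propanoyloxy)-11-Sp-11-[(triethylsilyl)oxy]undec-2-enoate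
Conditions: 21, SnCl4 (1.1 equiv), CH2Cl2, −78 °C, 10 min; then 12 (1.2 equiv), −78 °C; H2O
Reagents that add atoms: none
Why: Chelation-controlled Hosomi–Sakurai allylation in which SnCl4 bridges the C8 formyl oxygen and the C7 PMB ether oxygen so that the allylsilane terminus (C9) adds anti to C6 and gives the C7/C8 syn (8S) alcohol, loss of silicon leaving the C10 exo-methylene needed for the next stereocentre.

Step 16
Reactants: 22 C8 alcohol
Product: 23 C8 3-methylbutanoate of 22
Conditions: isovaleric anhydride, Et3N, DMAP, CH2Cl2, rt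
Reagents that add atoms: 3-methylbutanoic anhydride, CC(C)CC(=O)OC(=O)CC(C)C
Why: DMAP-catalysed acylation of the only free hydroxyl installs the final C8 ester and removes the homoallylic hydroxyl that would otherwise compete as a directing group in step 18.

Step 17
Reactants: 23 bis-silyl ether
Product: 24 C11 alcohol (triethylsilyl group removed from 23)
Conditions: HF·pyridine, pyridine, THF, 0 °C
Reagents that add atoms: none
Why: Buffered fluoride cleaves the secondary triethylsilyl ether far faster than the bulkier TBS ether (selective desilylation), freeing C11–OH without touching esters or the spiroketal.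

Step 18
Reactants: 24 allylic alcohol
Product: 25 methyl (2E,5R,6S,7S,8S,10S,11S)-11-hydroxy-7-[(4-methoxybenzyl)oxy]-2,6,10-trimethyl-8-[(3-methylbutanoyl)oxy]-5-(propanoyloxy)-11-Sp-undec-2-enoate
Conditions: H2 (50 bar), [Rh(nbd)(dppb)]BF4 (10 mol %), CH2Cl2, rt
Reagents that add atoms: none
Why: Hydroxyl-directed homogeneous hydrogenation in which the cationic rhodium complex binds C11–OH and the 1,1-disubstituted alkene and delivers H2 to the oxygen-bound face of the conformer with least A(1,2) strain, giving the 10,11-anti (10S) methyl group, while the trisubstituted enoate has no bound hydroxyl and is left alone.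

Step 19
Reactants: 25 C11 alcohol
Product: 26 C11 3-methylbutanoate of 25 (8,11-bis ester)
Conditions: isovaleric anhydride, Et3N, DMAP (1 equiv), CH2Cl2, 35 °C
Reagents that add atoms: 3-methylbutanoic anhydride, CC(C)CC(=O)OC(=O)CC(C)C
Why: Forced DMAP acylation of the hindered secondary alcohol installs the final C11 ester with retention while C21 stays masked as its TBS ether.

Step 20
Reactants: 26 PMB ether
Product: 27 C7 alcohol (PMB removed from 26)
Conditions: DDQ, CH2Cl2/pH 7 buffer, 0 °C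
Reagents that add atoms: none
Why: Oxidative PMB cleavage (benzylic hydride abstraction by DDQ and hydrolysis of the oxocarbenium) under neutral conditions leaves all esters, the enoate, the TBS ether and the spiroketal in place.

Step 21
Reactants: 27 C7 alcohol
Product: 28 methyl (2E,5R,6S,7S,8S,10S,11S)-7-(acetyloxy)-2,6,10-trimethyl-8,11-bis[(3-methylbutanoyl)oxy]-5-(propanoyloxy)-11-Sp-undec-2-enoate
Conditions: Ac2O, pyridine, cat. DMAP, CH2Cl2, 0 °C
Reagents that add atoms: acetic anhydride, CC(=O)OC(C)=O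
Why: Rapid DMAP-catalysed acetylation of the newly freed C7 hydroxyl outruns acyl migration and installs the last ester with retention.

Step 22
Reactants: 28 C21 silyl ether
Product: 29 CNP0165569.4
Conditions: HF·pyridine, THF, rt
Reagents that add atoms: none
Why: Fluoride desilylation of the α-silyloxy ketone liberates the C21 hydroxyl under mildly acidic conditions that do not epimerise C21, migrate acyl groups or open the thermodynamic spiroketal.

**Compound list**
1 | (3S)-3,7-dimethyloct-6-enoic acid, (S)-citronellic acid | CC(C)=CCC[C@H](C)CC(=O)O | starting material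
2 | (3S)-3,7-dimethyloct-6-enoyl chloride | CC(C)=CCC[C@H](C)CC(=O)Cl | intermediate
3 | (4Z)-4-[(2S)-2,6-dimethylhept-5-en-1-ylidene]-3-[(2S)-6-methylhept-5-en-2-yl]oxetan-2-one (alkylketene dimer, C3 epimers) | O=C1O/C(=C\[C@@H](C)CCC=C(C)C)C1[C@@H](C)CCC=C(C)C | intermediate
4 | (6S,10S)-2,6,10,14-tetramethylpentadeca-2,13-dien-8-one | CC(C)=CCC[C@H](C)CC(=O)C[C@@H](C)CCC=C(C)C | intermediate
5 | (3E,6S,10S,12E)-2,14-dihydroxy-2,6,10,14-tetramethylpentadeca-3,12-dien-8-one | CC(C)(O)/C=C/C[C@H](C)CC(=O)C[C@@H](C)C/C=C/C(C)(C)O | intermediate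
6 | (2S,4S,6S,8S,10S)-4,10-dimethyl-2,8-bis(2-methylprop-1-en-1-yl)-1,7-dioxaspiro[5.5]undecane | CC(C)=C[C@@H]1C[C@H](C)C[C@]2(C[C@@H](C)C[C@@H](C=C(C)C)O2)O1 | intermediate
7 | (2S,4S,6S,8S,10S)-4,10-dimethyl-1,7-dioxaspiro[5.5]undecane-2,8-dicarbaldehyde | O=C[C@@H]1C[C@H](C)C[C@]2(C[C@@H](C)C[C@@H](C=O)O2)O1 | intermediate
8 | (2S,4S,6S,8S,10S)-8-[(1R)-2-ethoxy-1-hydroxyprop-2-en-1-yl]-4,10-dimethyl-1,7-dioxaspiro[5.5]undecane-2-carbaldehyde | O=C[C@@H]1C[C@H](C)C[C@]2(C[C@@H](C)C[C@@H]([C@@H](O)C(=C)OCC)O2)O1 | intermediate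
9 | (2S,4S,6S,8S,10S)-8-[(1R)-1-{[tert-butyl(dimethyl)silyl]oxy}-2-ethoxyprop-2-en-1-yl]-4,10-dimethyl-1,7-dioxaspiro[5.5]undecane-2-carbaldehyde | O=C[C@@H]1C[C@H](C)C[C@]2(C[C@@H](C)C[C@@H]([C@@H](O[Si](C)(C)C(C)(C)C)C(=C)OCC)O2)O1 | intermediate
10 | (1S)-1-[(2S,4S,6S,8S,10S)-8-[(1R)-1-{[tert-butyl(dimethyl)silyl]oxy}-2-ethoxyprop-2-en-1-yl]-4,10-dimethyl-1,7-dioxaspiro[5.5]undecan-2-yl]-2-[(trimethylsilyl)methyl]prop-2-en-1-ol | C=C(C[Si](C)(C)C)[C@H](O)[C@@H]1C[C@H](C)C[C@]2(C[C@@H](C)C[C@@H]([C@@H](O[Si](C)(C)C(C)(C)C)C(=C)OCC)O2)O1 | intermediate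
11 | (1R)-1-{[tert-butyl(dimethyl)silyl]oxy}-1-[(2S,4S,6S,8S,10S)-8-{(1S)-1-hydroxy-2-[(trimethylsilyl)methyl]prop-2-en-1-yl}-4,10-dimethyl-1,7-dioxaspiro[5.5]undecan-2-yl]propan-2-one | C=C(C[Si](C)(C)C)[C@H](O)[C@@H]1C[C@H](C)C[C@]2(C[C@@H](C)C[C@@H]([C@@H](O[Si](C)(C)C(C)(C)C)C(C)=O)O2)O1 | intermediate
12 | (1R)-1-{[tert-butyl(dimethyl)silyl]oxy}-1-[(2S,4S,6S,8S,10S)-4,10-dimethyl-8-{(1S)-1-[(triethylsilyl)oxy]-2-[(trimethylsilyl)methyl]prop-2-en-1-yl}-1,7-dioxaspiro[5.5]undecan-2-yl]propan-2-one | C=C(C[Si](C)(C)C)[C@H](O[Si](CC)(CC)CC)[C@@H]1C[C@H](C)C[C@]2(C[C@@H](C)C[C@@H]([C@@H](O[Si](C)(C)C(C)(C)C)C(C)=O)O2)O1 | intermediate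
13 | methyl (2E)-2-methylbut-2-enoate, methyl tiglate | C/C=C(\C)C(=O)OC | starting material
14 | tert-butyl[(1-methoxy-2-methylbuta-1,3-dien-1-yl)oxy]dimethylsilane (ketene acetal geometry immaterial) | C=CC(C)=C(OC)O[Si](C)(C)C(C)(C)C | intermediate
15 | (4R)-2,2-dimethyl-1,3-dioxolane-4-carbaldehyde, (R)-glyceraldehyde acetonide | O=C[C@H]1COC(C)(C)O1 | starting material
16 | (1S,2S)-1-[(4R)-2,2-dimethyl-1,3-dioxolan-4-yl]-2-methylbut-3-en-1-ol | C=C[C@H](C)[C@H](O)[C@H]1COC(C)(C)O1 | intermediate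
17 | (4R)-4-{(1S,2S)-1-[(4-methoxybenzyl)oxy]-2-methylbut-3-en-1-yl}-2,2-dimethyl-1,3-dioxolane | C=C[C@H](C)[C@H](OCc1ccc(OC)cc1)[C@H]1COC(C)(C)O1 | intermediate
18 | (2R,3S)-3-[(4R)-2,2-dimethyl-1,3-dioxolan-4-yl]-3-[(4-methoxybenzyl)oxy]-2-methylpropanal | O=C[C@H](C)[C@H](OCc1ccc(OC)cc1)[C@H]1COC(C)(C)O1 | intermediate
19 | methyl (2E,5R,6S,7S)-7-[(4R)-2,2-dimethyl-1,3-dioxolan-4-yl]-5-hydroxy-7-[(4-methoxybenzyl)oxy]-2,6-dimethylhept-2-enoate | O[C@H](C/C=C(\C)C(=O)OC)[C@H](C)[C@H](OCc1ccc(OC)cc1)[C@H]1COC(C)(C)O1 | intermediate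
20 | methyl (2E,5R,6S,7S)-7-[(4R)-2,2-dimethyl-1,3-dioxolan-4-yl]-7-[(4-methoxybenzyl)oxy]-2,6-dimethyl-5-(propanoyloxy)hept-2-enoate | CCC(=O)O[C@H](C/C=C(\C)C(=O)OC)[C@H](C)[C@H](OCc1ccc(OC)cc1)[C@H]1COC(C)(C)O1 | intermediate
21 | methyl (2E,5R,6S,7S)-7-[(4-methoxybenzyl)oxy]-2,6-dimethyl-8-oxo-5-(propanoyloxy)oct-2-enoate | CCC(=O)O[C@H](C/C=C(\C)C(=O)OC)[C@H](C)[C@H](OCc1ccc(OC)cc1)C=O | intermediate
22 | methyl (2E,5R,6S,7S,8S,11S)-8-hydroxy-7-[(4-methoxybenzyl)oxy]-2,6-dimethyl-10-methylidene-5-(propanoyloxy)-11-Sp-11-[(triethylsilyl)oxy]undec-2-enoate | CCC(=O)O[C@H](C/C=C(\C)C(=O)OC)[C@H](C)[C@H](OCc1ccc(OC)cc1)[C@H](CC(=C)[C@H](O[Si](CC)(CC)CC)[C@@H]1C[C@H](C)C[C@]2(C[C@@H](C)C[C@@H]([C@@H](O[Si](C)(C)C(C)(C)C)C(C)=O)O2)O1)O | intermediate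
23 | methyl (2E,5R,6S,7S,8S,11S)-7-[(4-methoxybenzyl)oxy]-2,6-dimethyl-10-methylidene-8-[(3-methylbutanoyl)oxy]-5-(propanoyloxy)-11-Sp-11-[(triethylsilyl)oxy]undec-2-enoate | CCC(=O)O[C@H](C/C=C(\C)C(=O)OC)[C@H](C)[C@H](OCc1ccc(OC)cc1)[C@H](CC(=C)[C@H](O[Si](CC)(CC)CC)[C@@H]1C[C@H](C)C[C@]2(C[C@@H](C)C[C@@H]([C@@H](O[Si](C)(C)C(C)(C)C)C(C)=O)O2)O1)OC(=O)CC(C)C | intermediate
24 | methyl (2E,5R,6S,7S,8S,11S)-11-hydroxy-7-[(4-methoxybenzyl)oxy]-2,6-dimethyl-10-methylidene-8-[(3-methylbutanoyl)oxy]-5-(propanoyloxy)-11-Sp-undec-2-enoate | CCC(=O)O[C@H](C/C=C(\C)C(=O)OC)[C@H](C)[C@H](OCc1ccc(OC)cc1)[C@H](CC(=C)[C@H](O)[C@@H]1C[C@H](C)C[C@]2(C[C@@H](C)C[C@@H]([C@@H](O[Si](C)(C)C(C)(C)C)C(C)=O)O2)O1)OC(=O)CC(C)C | intermediate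
25 | methyl (2E,5R,6S,7S,8S,10S,11S)-11-hydroxy-7-[(4-methoxybenzyl)oxy]-2,6,10-trimethyl-8-[(3-methylbutanoyl)oxy]-5-(propanoyloxy)-11-Sp-undec-2-enoate | CCC(=O)O[C@H](C/C=C(\C)C(=O)OC)[C@H](C)[C@H](OCc1ccc(OC)cc1)[C@H](C[C@H](C)[C@H](O)[C@@H]1C[C@H](C)C[C@]2(C[C@@H](C)C[C@@H]([C@@H](O[Si](C)(C)C(C)(C)C)C(C)=O)O2)O1)OC(=O)CC(C)C | intermediate
26 | methyl (2E,5R,6S,7S,8S,10S,11S)-7-[(4-methoxybenzyl)oxy]-2,6,10-trimethyl-8,11-bis[(3-methylbutanoyl)oxy]-5-(propanoyloxy)-11-Sp-undec-2-enoate | CCC(=O)O[C@H](C/C=C(\C)C(=O)OC)[C@H](C)[C@H](OCc1ccc(OC)cc1)[C@H](C[C@H](C)[C@H](OC(=O)CC(C)C)[C@@H]1C[C@H](C)C[C@]2(C[C@@H](C)C[C@@H]([C@@H](O[Si](C)(C)C(C)(C)C)C(C)=O)O2)O1)OC(=O)CC(C)C | intermediate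
27 | methyl (2E,5R,6R,7S,8S,10S,11S)-7-hydroxy-2,6,10-trimethyl-8,11-bis[(3-methylbutanoyl)oxy]-5-(propanoyloxy)-11-Sp-undec-2-enoate (6R by priority only, geometry unchanged) | CCC(=O)O[C@H](C/C=C(\C)C(=O)OC)[C@H](C)[C@H](O)[C@H](C[C@H](C)[C@H](OC(=O)CC(C)C)[C@@H]1C[C@H](C)C[C@]2(C[C@@H](C)C[C@@H]([C@@H](O[Si](C)(C)C(C)(C)C)C(C)=O)O2)O1)OC(=O)CC(C)C | intermediate
28 | methyl (2E,5R,6S,7S,8S,10S,11S)-7-(acetyloxy)-2,6,10-trimethyl-8,11-bis[(3-methylbutanoyl)oxy]-5-(propanoyloxy)-11-Sp-undec-2-enoate | CCC(=O)O[C@H](C/C=C(\C)C(=O)OC)[C@H](C)[C@H](OC(C)=O)[C@H](C[C@H](C)[C@H](OC(=O)CC(C)C)[C@@H]1C[C@H](C)C[C@]2(C[C@@H](C)C[C@@H]([C@@H](O[Si](C)(C)C(C)(C)C)C(C)=O)O2)O1)OC(=O)CC(C)C | intermediate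
29 | methyl (2E,5R,6S,7S,8S,10S,11S)-7-(acetyloxy)-11-[(2S,4S,6S,8S,10S)-8-[(1R)-1-hydroxy-2-oxopropyl]-4,10-dimethyl-1,7-dioxaspiro[5.5]undecan-2-yl]-2,6,10-trimethyl-8,11-bis[(3-methylbutanoyl)oxy]-5-(propanoyloxy)undec-2-enoate, CNP0165569.4 | CCC(=O)O[C@H](C/C=C(\C)C(=O)OC)[C@H](C)[C@H](OC(C)=O)[C@H](C[C@H](C)[C@H](OC(=O)CC(C)C)[C@@H]1C[C@H](C)C[C@]2(C[C@@H](C)C[C@@H]([C@@H](O)C(C)=O)O2)O1)OC(=O)CC(C)C | target

**Step count and weak points**
Total steps: 22. Longest linear sequence: 15 (steps 1–7, then 15–22); the C1–C8 branch (steps 8–14) joins at step 15.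

Most likely to fail:

Step 2 (the proposed electrochemical cascade; risks are over-oxidation of the product alkenes and incomplete ring closure). The fallback sets out from 4 and comes back at 6 using known reactions. 4 is treated with PhSeCl in MeCN/H2O to give the Markovnikov bis(β-hydroxy selenide) (6S,10S)-2,14-dihydroxy-2,6,10,14-tetramethyl-3,13-bis(phenylselanyl)pentadecan-8-one F1. Oxidation with H2O2 and selenoxide syn-elimination then give keto-diol 5, which is isolated. Catalytic Re2O7 in CH2Cl2 transposes both tertiary allylic alcohols and closes the spiroketal under the same thermodynamic control to give 6.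

Step 15 (fragment union; the strong Lewis acid may damage the silyl ethers, the PMB ether or the spiroketal, or chelation control may be eroded). The fallback sets out from 12 and comes back at 22. Bromodesilylation of 12 with N-bromosuccinimide in CH2Cl2 at −78 °C gives, with allyl transposition, the 2-substituted allyl bromide (1R)-1-{[tert-butyl(dimethyl)silyl]oxy}-1-[(2S,4S,6S,8S,10S)-8-{(1S)-2-(bromomethyl)-1-[(triethylsilyl)oxy]prop-2-en-1-yl}-4,10-dimethyl-1,7-dioxaspiro[5.5]undecan-2-yl]propan-2-one F2. An indium-mediated Barbier allylation of aldehyde 21 with F2 (In powder, THF/H2O, rt) then forms the C8–C9 bond without a strong Lewis acid, with the syn preference typical of α-alkoxy aldehydes, and returns 22.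

Step 18 (directed hydrogenation; risks are alkene isomerisation, partial enoate reduction or low diastereoselectivity on the crowded substrate). The fallback sets out from 23 and comes back at 25. RhCl(PPh3)3-catalysed hydroboration of silyl ether 23 with catecholborane at −20 °C (the syn-selective mode for 1,1-disubstituted allylic silyl ethers, which here places the new C10 hydrogen as required) gives the primary alkyl catecholboronate methyl (2E,5R,6S,7S,8S,10S,11S)-10-[(1,3,2-benzodioxaborol-2-yl)methyl]-7-[(4-methoxybenzyl)oxy]-2,6-dimethyl-8-[(3-methylbutanoyl)oxy]-5-(propanoyloxy)-11-Sp-11-[(triethylsilyl)oxy]undec-2-enoate F3. Radical protodeboronation with 4-tert-butylcatechol converts the CH2–B group into the C10 methyl group and gives the triethylsilyl ether of 25, F4. HF·pyridine in pyridine/THF then removes the triethylsilyl group to give 25.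

**Further compounds**
F1 | step 2 | (6S,10S)-2,14-dihydroxy-2,6,10,14-tetramethyl-3,13-bis(phenylselanyl)pentadecan-8-one (C3/C13 epimers) | CC(C)(O)C([Se]c1ccccc1)CC[C@H](C)CC(=O)C[C@@H](C)CCC([Se]c1ccccc1)C(C)(C)O
F2 | step 15 | (1R)-1-{[tert-butyl(dimethyl)silyl]oxy}-1-[(2S,4S,6S,8S,10S)-8-{(1S)-2-(bromomethyl)-1-[(triethylsilyl)oxy]prop-2-en-1-yl}-4,10-dimethyl-1,7-dioxaspiro[5.5]undecan-2-yl]propan-2-one | C=C(CBr)[C@H](O[Si](CC)(CC)CC)[C@@H]1C[C@H](C)C[C@]2(C[C@@H](C)C[C@@H]([C@@H](O[Si](C)(C)C(C)(C)C)C(C)=O)O2)O1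
F3 | step 18 | methyl (2E,5R,6S,7S,8S,10S,11S)-10-[(1,3,2-benzodioxaborol-2-yl)methyl]-7-[(4-methoxybenzyl)oxy]-2,6-dimethyl-8-[(3-methylbutanoyl)oxy]-5-(propanoyloxy)-11-Sp-11-[(triethylsilyl)oxy]undec-2-enoate | CCC(=O)O[C@H](C/C=C(\C)C(=O)OC)[C@H](C)[C@H](OCc1ccc(OC)cc1)[C@H](C[C@H](CB1Oc2ccccc2O1)[C@H](O[Si](CC)(CC)CC)[C@@H]1C[C@H](C)C[C@]2(C[C@@H](C)C[C@@H]([C@@H](O[Si](C)(C)C(C)(C)C)C(C)=O)O2)O1)OC(=O)CC(C)C
F4 | step 18 | methyl (2E,5R,6S,7S,8S,10S,11S)-7-[(4-methoxybenzyl)oxy]-2,6,10-trimethyl-8-[(3-methylbutanoyl)oxy]-5-(propanoyloxy)-11-Sp-11-[(triethylsilyl)oxy]undec-2-enoate | CCC(=O)O[C@H](C/C=C(\C)C(=O)OC)[C@H](C)[C@H](OCc1ccc(OC)cc1)[C@H](C[C@H](C)[C@H](O[Si](CC)(CC)CC)[C@@H]1C[C@H](C)C[C@]2(C[C@@H](C)C[C@@H]([C@@H](O[Si](C)(C)C(C)(C)C)C(C)=O)O2)O1)OC(=O)CC(C)C
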